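**Assumptions.** (i) Germacranolide numbering is used, with C8–O the lactone oxygen and C9=C10 the ring-cis alkene; the target is (4R,6R,7R,8R). (ii) The 2-methylfuran-derived stannane and similar simple reagents are commercial or one step from commercial material. (iii) The C6 ketone reduction is assumed to follow Felkin–Anh control (C7–C8 as the large group), which predicts the 6R alcohol.

## Retrosynthetic overview
1. The target comes from an α-methylene installation (Mannich, then elimination) and tiglate esterification of a 10-membered hydroxy-furanone lactone. The furanone comes from oxidation of an allylic alcohol.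
2. The 10-membered carbocycle, already carrying the 1,4-epoxy bridge, comes from a transannular alkoxide-triggered (Grob-type) cleavage of the C1–C6 bond of an exo-epoxy-7-oxanorbornane. This is a 6→10 ring expansion and also unmasks the C6 ketone and the C1=C2 enol ether.
3. The oxanorbornane comes from an intramolecular Diels–Alder of a furan (IMDAF) onto a tethered TBS enol ether. The Z-alkene and trans-γ-lactone in the tether set C4 relative to C7 and C8.
4. The tether comes from a Stille coupling of a Z-vinyl iodide with a furylstannane. The trans-lactone and C6 methyl ketone come from an Evans syn aldol of (Z)-3-iodobutenal with a succinyl imide.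

## Route

**Step 1**
Reactants: 1 (2-butyn-1-ol)
Product: 2 ((Z)-3-iodobut-2-en-1-ol)
Conditions: Red-Al, THF, 0 °C; EtOAc; then I2, −78 °C
Reagents that add atoms: iodine, II
Why: Trans-hydroalumination directed by the alkoxide gives a five-membered oxa-aluminacycle, and iodinolysis then delivers the Z-vinyl iodide (Corey/Denmark hydroalumination–iodination).

**Step 2**
Reactants: 2
Product: 3 ((Z)-3-iodobut-2-enal)
Conditions: Dess–Martin periodinane, NaHCO3, CH2Cl2, 0 °C
Reagents that add atoms: none
Why: Mild, non-isomerizing oxidation of a primary allylic alcohol to the enal.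

**Step 3**
Reactants: 4 ((S)-4-benzyloxazolidin-2-one); 5 (mono-tert-butyl succinate)
Product: 6 (tert-butyl 4-[(4S)-4-benzyl-2-oxooxazolidin-3-yl]-4-oxobutanoate)
Conditions: 5, PivCl, Et3N, THF, −20 °C; then 4, LiCl, 0 °C → rt
Reagents that add atoms: none (PivCl is lost as pivalate)
Why: Mixed-anhydride N-acylation of the oxazolidinone (Evans acylation).

**Step 4**
Reactants: 6; 3
Product: 7 (tert-butyl (3S,4S,5Z)-3-{[(4S)-4-benzyl-2-oxo-oxazolidin-3-yl]carbonyl}-4-hydroxy-6-iodohept-5-enoate)
Conditions: Bu2BOTf, iPr2NEt, CH2Cl2, −78 → 0 °C; then 3, −78 → 0 °C; H2O2, pH 7 buffer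
Reagents that add atoms: none (boron is removed on work-up)
Why: The imide Z-boron enolate (the ester CH2 is not enolized) reacts through a Zimmerman–Traxler chair (Evans syn aldol). The (S)-auxiliary sets C7 = S and C8 as drawn, giving the syn adduct that becomes the trans-lactone.

**Step 5**
Reactants: 7
Product: 8 (tert-butyl (3S,4S,5Z)-4-hydroxy-6-iodo-3-[methoxy(methyl)carbamoyl]hept-5-enoate; auxiliary 4 recovered)
Conditions: MeNH(OMe)·HCl, AlMe3, CH2Cl2, 0 °C
Reagents that add atoms: N,O-dimethylhydroxylamine, CNOC (as its HCl salt)
Why: Al-mediated transamidation of the more electrophilic imide (Weinreb amination), leaving the hindered tert-butyl ester and vinyl iodide intact; no stereocenter is touched.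

**Step 6**
Reactants: 8
Product: 9 (tert-butyl (3S,4S,5Z)-3-acetyl-4-hydroxy-6-iodohept-5-enoate)
Conditions: MeMgBr (3 equiv), THF, −20 → 0 °C
Reagents that add atoms: methylmagnesium bromide, C[Mg]Br
Why: Weinreb ketone synthesis; the chelated tetrahedral intermediate prevents over-addition, and the free alkoxide does not trigger retro-aldol because the ketone forms only on quench.

**Step 7**
Reactants: 9
Product: 10 ((4S,5S)-4-acetyl-5-[(1Z)-2-iodoprop-1-enyl]oxolan-2-one, trans-4,5-disubstituted)
Conditions: TFA, CH2Cl2, 0 °C → rt; then PPTS, PhMe, 40 °C if needed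
Reagents that add atoms: none
Why: Acidolysis of the tert-butyl ester followed by γ-lactonization. No furan is present yet, so the acid-labile furyl-allylic lactone is not at risk. Any epimerization at C7 would favour the same trans isomer.

**Step 8**
Reactants: 11 (2-methylfuran)
Product: 12 (2-methyl-5-(tributylstannyl)furan)
Conditions: n-BuLi, THF, −78 → 0 °C; then Bu3SnCl
Reagents that add atoms: tributyltin chloride, CCCC[Sn](Cl)(CCCC)CCCC
Why: α-Lithiation of the furan followed by stannylation.

**Step 9**
Reactants: 10; 12
Product: 13 ((4S,5R)-4-acetyl-5-[(1Z)-2-(5-methylfuran-2-yl)prop-1-enyl]oxolan-2-one)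
Conditions: Pd2(dba)3, AsPh3, CuI, DMF, 45 °C
Reagents that add atoms: none (the furyl group comes from 12)
Why: Stille coupling under base-free conditions, which avoids E1cB opening of the β-acyloxy ketone. It proceeds with retention, so the alkene stays Z (furan cis to C8).

**Step 10**
Reactants: 13
Product: 14 ((4S,5R)-4-{1-[(TBS)oxy]ethenyl}-5-[(1Z)-2-(5-methylfuran-2-yl)prop-1-enyl]oxolan-2-one)
Conditions: LiHMDS (1.05 equiv), THF, −78 °C; then TBSOTf, −78 °C
Reagents that add atoms: TBSOTf, CC(C)(C)[Si](C)(C)OS(=O)(=O)C(F)(F)F
Why: Kinetic deprotonation takes the unhindered ketone CH3 (not the tertiary C7–H or the lactone C11–H2), and the terminal enol silane is the IMDAF dienophile. An enolate at C5 cannot undergo E1cB loss of the C8 carboxylate.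

**Step 11**
Reactants: 14
Product: 15 (exo IMDAF adduct: 7-oxanorbornene bridged C1–O–C4, C4–Me, C6–OTBS, fused at C1–C6 to the cyclohexene bearing the trans-lactone; SMILES below)
Conditions: PhMe (0.01 M), BHT, K2CO3, 110 °C, sealed tube (or 12 kbar, CH2Cl2, 25 °C)
Reagents that add atoms: none
Why: Proposed new method: thermal IMDAF of an unactivated 1,1-disubstituted silyl enol ether on a 2-alkenylfuran, forming vicinal quaternary centres at C1–C6 (closest known reaction: IMDAF to 7-oxanorbornenes). The Z-alkene pre-organizes the four-atom tether, the trans-lactone forces both its bonds pseudo-equatorial in the chair-like exo TS, and this fixes the furan face, so C4 (R) is set relative to C7/C8 (C1 follows from the bridged skeleton and C6 is later destroyed). Heat or pressure is used because the reaction is reversible.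

**Step 12**
Reactants: 15
Product: 16 (exo-2,3-epoxide of the oxanorbornane)
Conditions: DMDO (acetone solution), CH2Cl2, −20 °C
Reagents that add atoms: dimethyldioxirane, CC1(C)OO1 (one O is retained)
Why: Electrophilic epoxidation occurs on the strained, open exo face of the oxanorbornene alkene (syn to the O-bridge, as is usual for 7-oxanorbornenes). The C9=C10 alkene is shielded by the C1 quaternary centre and deactivated by two allylic oxygens.

**Step 13**
Reactants: 16
Product: 17 (10-membered ring: dihydrofuran C1=C2, C3–OH (3S), C6 ketone, trans-lactone; SMILES below)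
Conditions: TBAF–AcOH (1:1), THF, 0 °C
Reagents that add atoms: none
Why: Proposed new method: fluoride unmasks the C6 tertiary alkoxide, which fragments with the exo C2–O epoxide bond antiperiplanar to C1–C6 (the geometry of an exo leaving group in 2-norbornyl systems). This gives C6=O, C1=C2 and C3–O⁻, expanding the six-membered ring to the ten-membered carbocycle (closest known reaction: epoxy-alkoxide Grob fragmentation). C4, C7, C8 and the Z-alkene are untouched, and the C3 alcohol is temporary.

**Step 14**
Reactants: 17
Product: 18 (furan-3(2H)-one with C6 ketone)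
Conditions: activated MnO2, CH2Cl2, rt
Reagents that add atoms: none
Why: Chemoselective oxidation of the allylic alcohol, which is vinylogous to the enol ether, gives the 3(2H)-furanone. Neutral conditions protect this acid-labile glycal-like alcohol.

**Step 15**
Reactants: 18
Product: 19 ((4R,6R,7R,8R)-6-hydroxy compound)
Conditions: Zn(BH4)2, Et2O, −20 °C
Reagents that add atoms: none
Why: Hydride reduction of the more electrophilic C6 ketone (the vinylogous-ester C3 carbonyl and the lactone are untouched). Felkin–Anh attack anti to the large C7–C8 bond sets 6R.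

**Step 16**
Reactants: 19
Product: 20 (C6 tiglate, α-unsubstituted lactone)
Conditions: tiglic acid, 2,4,6-Cl3C6H2COCl, Et3N, then 19, DMAP, PhMe, rt
Reagents that add atoms: tiglic acid, C/C=C(\C)C(=O)O
Why: Yamaguchi esterification keeps the E-enoate geometry and leaves C6 configured (no inversion).

**Step 17**
Reactants: 20
Product: 21 (α-dimethylaminomethyl lactone)
Conditions: LiHMDS, THF, −78 °C; then Me2N⁺=CH2 I⁻
Reagents that add atoms: Eschenmoser's salt, C[N+](C)=C.[I-]
Why: The lactone α-CH2 is the only acidic position in 20, since the furanone C2–H is vinylic and C4 is quaternary. Mannich aminomethylation of the enolate follows; the new C11 stereocentre is destroyed in the next step.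

**Step 18**
Reactants: 21
Product: 22 (Atripliciolide tiglate)
Conditions: MeI, CH2Cl2, rt; then sat. aq. NaHCO3
Reagents that add atoms: none (the NMe3 group is lost)
Why: Quaternization followed by Hofmann-type elimination gives the exocyclic α-methylene-γ-lactone without touching the furanone, tiglate or Z-alkene.

## Compound list
1 | 2-butyn-1-ol | CC#CCO | starting material
2 | (Z)-3-iodobut-2-en-1-ol | OC/C=C(/C)I | intermediate
3 | (Z)-3-iodobut-2-enal | O=C/C=C(/C)I | intermediate
4 | (S)-4-benzyloxazolidin-2-one | O=C1N[C@@H](Cc2ccccc2)CO1 | starting material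
5 | mono-tert-butyl succinate | CC(C)(C)OC(=O)CCC(=O)O | starting material
6 | succinyl Evans imide | CC(C)(C)OC(=O)CCC(=O)N1[C@@H](Cc2ccccc2)COC1=O | intermediate
7 | syn-aldol adduct | CC(C)(C)OC(=O)C[C@H](C(=O)N1[C@@H](Cc2ccccc2)COC1=O)[C@H](O)/C=C(/C)I | intermediate
8 | Weinreb amide | CC(C)(C)OC(=O)C[C@H](C(=O)N(C)OC)[C@H](O)/C=C(/C)I | intermediate
9 | β-hydroxy methyl ketone | CC(C)(C)OC(=O)C[C@H](C(C)=O)[C@H](O)/C=C(/C)I | intermediate
10 | trans-acetyl lactone, vinyl iodide | CC(=O)[C@H]1CC(=O)O[C@@H]1/C=C(/C)I | intermediate
11 | 2-methylfuran | Cc1ccco1 | starting material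
12 | 2-methyl-5-(tributylstannyl)furan | CCCC[Sn](CCCC)(CCCC)c1ccc(C)o1 | intermediate
13 | furyl lactone | CC(=O)[C@H]1CC(=O)O[C@@H]1/C=C(/C)c1ccc(C)o1 | intermediate
14 | TBS enol ether | C=C(O[Si](C)(C)C(C)(C)C)[C@H]1CC(=O)O[C@@H]1/C=C(/C)c1ccc(C)o1 | intermediate
15 | IMDAF adduct | C[C@@]12C=C[C@]3(O1)C(C)=C[C@H]4OC(=O)C[C@@H]4[C@@]3(O[Si](C)(C)C(C)(C)C)C2 | intermediate
16 | exo-epoxide | C[C@@]12[C@H]3O[C@H]3[C@]4(O1)C(C)=C[C@H]5OC(=O)C[C@@H]5[C@@]4(O[Si](C)(C)C(C)(C)C)C2 | intermediate
17 | ring-expanded hydroxy-dihydrofuran ketone | C1C(=O)O[C@@H]2/C=C(/C)C3=C[C@H](O)[C@@](C)(CC(=O)[C@@H]12)O3 | intermediate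
18 | furanone ketone | C1C(=O)O[C@@H]2/C=C(/C)C3=CC(=O)[C@@](C)(CC(=O)[C@@H]12)O3 | intermediate
19 | 6-hydroxy compound | C1C(=O)O[C@@H]2/C=C(/C)C3=CC(=O)[C@@](C)(C[C@@H](O)[C@@H]12)O3 | intermediate
20 | tiglate, saturated lactone | C1C(=O)O[C@@H]2/C=C(/C)C3=CC(=O)[C@@](C)(C[C@@H](OC(=O)/C(C)=C/C)[C@@H]12)O3 | intermediate
21 | Mannich base | CN(C)CC1C(=O)O[C@@H]2/C=C(/C)C3=CC(=O)[C@@](C)(C[C@@H](OC(=O)/C(C)=C/C)[C@@H]12)O3 | intermediate
22 | Atripliciolide tiglate | C=C1C(=O)O[C@@H]2/C=C(/C)C3=CC(=O)[C@@](C)(C[C@@H](OC(=O)/C(C)=C/C)[C@@H]12)O3 | target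

**Total steps:** 18, including two short parallel branches (imide formation, Step 3; stannane, Step 8).
**Longest linear sequence:** 16 steps (Steps 1, 2, 4–7, 9–18).

**Three steps most likely to fail**
1. **Step 11 (IMDAF).** The dienophile is unactivated, the adduct has vicinal quaternary centres and the reaction is reversible; the C4 facial sense is also only predicted. Fallback: drop the Diels–Alder. Make the 3(2H)-furanone by ynone / tertiary-alcohol cyclization on an acyclic Evans-derived chain, and close the ten-membered ring by intramolecular NHK allylation at C7–C8, which forms the lactone at the same time.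
2. **Step 13 (fragmentation).** Basic fluoride may cause E1cB opening of the lactone from the new C6 ketone, or the ring strain may disfavour expansion. Fallback: run the Diels–Alder, epoxidation and fragmentation on an acyclic tether (C8–OTBS, CH2CO2tBu at C7) and lactonize after ring expansion.
3. **Step 12 (chemoselective epoxidation).** DMDO may attack the trisubstituted C9=C10 alkene. Fallback: OsO4 dihydroxylation of the strained alkene (sterically selective), conversion to the cyclic sulfate, then fluoride-triggered fragmentation with the sulfate as leaving group.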